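**Plan**

1. Numbering: chroman O1, C2 (CMe2), C3 (OH), C4 (CH2), C4a, C5 (OH), C6 (CH2 bridge), C7 (OH), C8 (acyl), C8a; the bridge ends at C3' of the pyrone.
2. The first cut removes the two bonds of the methylene bridge (C6–CH2 and CH2–C3'), which leaves the chromanol ketone, a one-carbon iminium unit and the pyrone; the pyrone is cut at its lactone C–O bond and at the C4'–C5' acyl bond.
3. The central cut takes C4–C3 and O1–C2 of the pyran ring. That ring has a benzylic CH2 (C4) ortho to the ether oxygen O1, a carbinol at C3 and an oxygen-bound CMe2 at C2, which is the imprint of an ortho-quinone methide (C8a=O, C4a=CH2) and Me2C=CH–B, with boron as the masked 3-hydroxyl.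
4. The last cuts are C4–C4a (ortho-formylation of a phenol, then reduction) and the aryl–acyl bond (Friedel–Crafts acylation of phloroglucinol).
5. Forward: acylphloroglucinol, then its dibenzyl ether (the ketone-chelated hydroxyl stays free), ortho CH2OH, [4+2] closure of the pyran ring, C–B to C–OH, debenzylation, and finally the methylene bridge to the pyrone, whose own ring is closed by lactonisation in a two-step branch.
6. Stereochemistry: the side-chain (S)-centre is bought as (S)-2-methylbutanoic acid; C3 (S) is set by a chiral Brønsted acid in the cycloaddition and passes from boron to oxygen with retention.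

Key step: step 5

Assumption: one enantiomer of the catalyst is taken to deliver the (3S)-boronate 10; the first run shows which, and the route is written for it.

**Route**

Step 1
Reactants: 1 phloroglucinol (benzene-1,3,5-triol); 2 (S)-2-methylbutanoic acid
Product: 4 (S)-2-methyl-1-(2,4,6-trihydroxyphenyl)butan-1-one, via (S)-2-methylbutanoyl chloride 3 (not isolated)
Conditions: 2, (COCl)2, DMF (cat.), CH2Cl2, 0 °C to rt, evaporate; then 1, AlCl3 (3.5 equiv), CH2Cl2/PhNO2, 0 °C to rt; aq. HCl
Reagents that add atoms: none
Why: Friedel–Crafts C-acylation of the very nucleophilic phloroglucinol by acid chloride 3 stops after one acyl group because the ketone deactivates the ring, and the low temperature should suppress ketene formation from 3, the one path that would erode the (S)-centre.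

Step 2
Reactants: 4 (S)-2-methyl-1-(2,4,6-trihydroxyphenyl)butan-1-one
Product: 5 (S)-1-[2,4-bis(benzyloxy)-6-hydroxyphenyl]-2-methylbutan-1-one
Conditions: BnBr (2.1 equiv), K2CO3 (2.2 equiv), DMF, rt
Reagents that add atoms: benzyl bromide, BrCc1ccccc1
Why: Williamson etherification under weak base takes the para hydroxyl and then one ortho hydroxyl while the last one, held in a hydrogen bond to the ketone, stays free, which is the usual pattern for acylphloroglucinols, and the conjugated phenoxide makes enolisation toward the stereocentre unlikely.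

Step 3
Reactants: 5 (S)-1-[2,4-bis(benzyloxy)-6-hydroxyphenyl]-2-methylbutan-1-one
Product: 6 4,6-bis(benzyloxy)-2-hydroxy-3-[(2S)-2-methylbutanoyl]benzaldehyde
Conditions: MgCl2 (2 equiv), Et3N (4 equiv), (CH2O)n (6 equiv), MeCN, reflux; aq. HCl
Reagents that add atoms: paraformaldehyde (formaldehyde), C=O
Why: Magnesium-mediated ortho-formylation (Casnati–Skattebøl) delivers formaldehyde from the magnesium phenoxide to the only free ortho carbon and a second formaldehyde oxidises the benzylic alkoxide by hydride transfer, so the carbon between the two benzyloxy groups should stay untouched.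

Step 4
Reactants: 6 4,6-bis(benzyloxy)-2-hydroxy-3-[(2S)-2-methylbutanoyl]benzaldehyde
Product: 7 (S)-1-[4,6-bis(benzyloxy)-2-hydroxy-3-(hydroxymethyl)phenyl]-2-methylbutan-1-one
Conditions: NaBH4 (1 equiv), THF/MeOH, −20 to 0 °C; pH 7 buffer
Reagents that add atoms: none
Why: Borohydride reduction should discriminate the aldehyde from the chelated, doubly ortho-substituted, alpha-branched aryl ketone, and a cold neutral work-up keeps the electron-rich salicyl alcohol from ionising early.

Step 5
Reactants: 7 (S)-1-[4,6-bis(benzyloxy)-2-hydroxy-3-(hydroxymethyl)phenyl]-2-methylbutan-1-one; 8 4,4,5,5-tetramethyl-2-(2-methylprop-1-en-1-yl)-1,3,2-dioxaborolane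
Product: 10 (S)-1-[(3S)-5,7-bis(benzyloxy)-2,2-dimethyl-3-(4,4,5,5-tetramethyl-1,3,2-dioxaborolan-2-yl)-3,4-dihydro-2H-chromen-8-yl]-2-methylbutan-1-one, via ortho-quinone methide 9 (not isolated)
Conditions: 8 (3 equiv), 3,3'-bis(2,4,6-triisopropylphenyl)-1,1'-binaphthyl-2,2'-diyl N-triflylphosphoramide (10 mol%, the enantiomer that gives the (3S)-boronate), 5 Å molecular sieves, toluene, −20 °C to rt, 7 added slowly
Reagents that add atoms: none
Why: Proposed new method: the acid ionises the benzylic alcohol of 7 to the hydrogen-bonded ortho-quinone methide 9 (a hydroxybenzyl cation paired with the chiral phosphoramidate), whose exocyclic CH2 bonds to the boron-bearing carbon of 8 because the charge that develops is then tertiary and stabilised by hyperconjugation with the adjacent C–B bond, after which the quinone methide oxygen closes on that tertiary carbon in an asynchronous inverse-demand hetero-Diels–Alder reaction that restores aromaticity. The closest known reaction type is the chiral phosphoric acid or N-triflylphosphoramide catalysed [4+2] of ortho-quinone methides, made from ortho-hydroxybenzyl alcohols, with styrenes and other unactivated or electron-rich alkenes; an alkenylboronic ester has not been shown as the two-carbon partner, and its known behaviour toward quinone methides is alkenyl transfer. The pyran ring is closed by the cycloaddition itself, C4–C3 first and O1–C2 second, a six-membered closure of the phenolic oxygen onto the tertiary cationic carbon. The one new stereocentre, C3, is fixed in the C–C bond-forming event by the catalyst, which covers one face of the quinone methide through its hydrogen bond to the carbonyl oxygen while the bulky dioxaborolane, set against H on the same carbon, should stay outside the catalyst pocket and away from the neighbouring benzyloxy group, so that one alkene face is offered; the side-chain (S)-centre is remote and untouched. The step needs regioselectivity (from the tertiary, beta-boryl polarity), a single quinone methide (the ketone-chelated hydroxyl is the only free phenol) and ring closure ahead of deboronation, alkenyl transfer or oligomerisation (favoured by the weakly Lewis-acidic pinacol ester, the sieves, the excess of 8 and the slow addition of 7).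

Step 6
Reactants: 10 (S)-1-[(3S)-5,7-bis(benzyloxy)-2,2-dimethyl-3-(4,4,5,5-tetramethyl-1,3,2-dioxaborolan-2-yl)-3,4-dihydro-2H-chromen-8-yl]-2-methylbutan-1-one
Product: 12 (S)-1-[(3S)-5,7-bis(benzyloxy)-3-hydroxy-2,2-dimethyl-3,4-dihydro-2H-chromen-8-yl]-2-methylbutan-1-one, via borate ester 11 (not isolated)
Conditions: Me3NO (anhydrous, 4 equiv), THF, 65 °C; then H2O, rt
Reagents that add atoms: trimethylamine N-oxide, C[N+](C)(C)[O-]
Why: Amine N-oxide oxidation of the C–B bond runs through a boron ate complex and a 1,2-shift of C3 from boron to oxygen with retention, so the (3S)-boronate should give the (3S)-alcohol once borate 11 is hydrolysed, and the neutral oxidant leaves the aryl ketone and its alpha-centre alone.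

Step 7
Reactants: 12 (S)-1-[(3S)-5,7-bis(benzyloxy)-3-hydroxy-2,2-dimethyl-3,4-dihydro-2H-chromen-8-yl]-2-methylbutan-1-one
Product: 13 (S)-2-methyl-1-[(3S)-3,5,7-trihydroxy-2,2-dimethyl-3,4-dihydro-2H-chromen-8-yl]butan-1-one
Conditions: H2 (1 atm), 10% Pd/C, EtOAc/MeOH, rt
Reagents that add atoms: none
Why: Catalytic hydrogenolysis removes the two aryl benzyl ethers, while the hydrogen-bonded hindered aryl ketone and the non-benzylic C–O bonds of the chromanol are expected to be inert at 1 atm and room temperature.

Step 8
Reactants: 14 methyl 3-oxopentanoate; 15 N-methoxy-N-methylpropanamide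
Product: 17 methyl 4-methyl-3,5-dioxoheptanoate, via keto ester dianion 16 (not isolated)
Conditions: 14, NaH (1.1 equiv), THF, 0 °C; n-BuLi (1.05 equiv), 0 °C; 15, −78 to 0 °C; aq. HCl
Reagents that add atoms: none
Why: Gamma-acylation of a beta-keto ester dianion, in which the more reactive terminal carbanion adds to the Weinreb amide to give a chelated tetrahedral adduct that releases the 3,5-diketo ester only on acidic work-up, so no second addition should occur.

Step 9
Reactants: 17 methyl 4-methyl-3,5-dioxoheptanoate
Product: 18 6-ethyl-4-hydroxy-5-methyl-2H-pyran-2-one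
Conditions: DBU (1.2 equiv), toluene, reflux; aq. HCl
Reagents that add atoms: none
Why: Base-mediated lactonisation of a 3,5-diketo ester, in which the C5 enolate oxygen attacks the ester carbonyl and methanol is lost, is the standard way to 4-hydroxy-2-pyrones.

Step 10
Reactants: 13 (S)-2-methyl-1-[(3S)-3,5,7-trihydroxy-2,2-dimethyl-3,4-dihydro-2H-chromen-8-yl]butan-1-one; 18 6-ethyl-4-hydroxy-5-methyl-2H-pyran-2-one
Product: 21 6-ethyl-4-hydroxy-5-methyl-3-{[(3S)-3,5,7-trihydroxy-2,2-dimethyl-8-[(2S)-2-methylbutanoyl]-3,4-dihydro-2H-chromen-6-yl]methyl}-2H-pyran-2-one, via pyrone Mannich base 19 (not isolated), via methylidene pyrandione 20 (not isolated)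
Conditions: 18, CH2=NMe2+ I− (1.05 equiv), MeCN, rt; then 13 (1.0 equiv), 60 °C
Reagents that add atoms: dimethylmethylideneammonium iodide (Eschenmoser's salt), C=[N+](C)C.[I-]
Why: Mannich reaction of pyrone 18 at C3 gives base 19, which loses dimethylamine to the strongly electrophilic enedione 20, and the phloroglucinol ring of 13 adds through C6, its only unsubstituted carbon, in a Friedel–Crafts-type conjugate addition, the established way to methylene-bridged acylphloroglucinol–pyrone dimers.

**Compound list**

1 | benzene-1,3,5-triol (phloroglucinol) | Oc1cc(O)cc(O)c1 | starting material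
2 | (S)-2-methylbutanoic acid | CC[C@H](C)C(=O)O | starting material
3 | (S)-2-methylbutanoyl chloride | CC[C@H](C)C(=O)Cl | intermediate
4 | (S)-2-methyl-1-(2,4,6-trihydroxyphenyl)butan-1-one | CC[C@H](C)C(=O)c1c(O)cc(O)cc1O | intermediate
5 | (S)-1-[2,4-bis(benzyloxy)-6-hydroxyphenyl]-2-methylbutan-1-one | CC[C@H](C)C(=O)c1c(O)cc(OCc2ccccc2)cc1OCc1ccccc1 | intermediate
6 | 4,6-bis(benzyloxy)-2-hydroxy-3-[(2S)-2-methylbutanoyl]benzaldehyde | CC[C@H](C)C(=O)c1c(O)c(C=O)c(OCc2ccccc2)cc1OCc1ccccc1 | intermediate
7 | (S)-1-[4,6-bis(benzyloxy)-2-hydroxy-3-(hydroxymethyl)phenyl]-2-methylbutan-1-one | CC[C@H](C)C(=O)c1c(O)c(CO)c(OCc2ccccc2)cc1OCc1ccccc1 | intermediate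
8 | 4,4,5,5-tetramethyl-2-(2-methylprop-1-en-1-yl)-1,3,2-dioxaborolane | CC(C)=CB1OC(C)(C)C(C)(C)O1 | starting material
9 | 3,5-bis(benzyloxy)-6-methylidene-2-[(2S)-2-methylbutanoyl]cyclohexa-2,4-dien-1-one (ortho-quinone methide) | C=C1C(=O)C(C(=O)[C@@H](C)CC)=C(OCc2ccccc2)C=C1OCc1ccccc1 | intermediate
10 | (S)-1-[(3S)-5,7-bis(benzyloxy)-2,2-dimethyl-3-(4,4,5,5-tetramethyl-1,3,2-dioxaborolan-2-yl)-3,4-dihydro-2H-chromen-8-yl]-2-methylbutan-1-one | CC[C@H](C)C(=O)c1c(OCc2ccccc2)cc(OCc2ccccc2)c2c1OC(C)(C)[C@@H](B1OC(C)(C)C(C)(C)O1)C2 | intermediate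
11 | (S)-1-[(3S)-5,7-bis(benzyloxy)-2,2-dimethyl-3-[(4,4,5,5-tetramethyl-1,3,2-dioxaborolan-2-yl)oxy]-3,4-dihydro-2H-chromen-8-yl]-2-methylbutan-1-one (borate ester) | CC[C@H](C)C(=O)c1c(OCc2ccccc2)cc(OCc2ccccc2)c2c1OC(C)(C)[C@@H](OB1OC(C)(C)C(C)(C)O1)C2 | intermediate
12 | (S)-1-[(3S)-5,7-bis(benzyloxy)-3-hydroxy-2,2-dimethyl-3,4-dihydro-2H-chromen-8-yl]-2-methylbutan-1-one | CC[C@H](C)C(=O)c1c(OCc2ccccc2)cc(OCc2ccccc2)c2c1OC(C)(C)[C@@H](O)C2 | intermediate
13 | (S)-2-methyl-1-[(3S)-3,5,7-trihydroxy-2,2-dimethyl-3,4-dihydro-2H-chromen-8-yl]butan-1-one | CC[C@H](C)C(=O)c1c(O)cc(O)c2c1OC(C)(C)[C@@H](O)C2 | intermediate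
14 | methyl 3-oxopentanoate | CCC(=O)CC(=O)OC | starting material
15 | N-methoxy-N-methylpropanamide | CCC(=O)N(C)OC | starting material
16 | sodium lithium 2,4-dianion (dienolate) of methyl 3-oxopentanoate | CC=C([O-])C=C([O-])OC.[Na+].[Li+] | intermediate
17 | methyl 4-methyl-3,5-dioxoheptanoate | CCC(=O)C(C)C(=O)CC(=O)OC | intermediate
18 | 6-ethyl-4-hydroxy-5-methyl-2H-pyran-2-one | CCc1oc(=O)cc(O)c1C | intermediate
19 | 3-[(dimethylamino)methyl]-6-ethyl-4-hydroxy-5-methyl-2H-pyran-2-one | CCc1oc(=O)c(CN(C)C)c(O)c1C | intermediate
20 | 6-ethyl-5-methyl-3-methylidene-2H-pyran-2,4(3H)-dione | CCC1=C(C)C(=O)C(=C)C(=O)O1 | intermediate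
21 | 6-ethyl-4-hydroxy-5-methyl-3-{[(3S)-3,5,7-trihydroxy-2,2-dimethyl-8-[(2S)-2-methylbutanoyl]-3,4-dihydro-2H-chromen-6-yl]methyl}-2H-pyran-2-one | CCc1oc(=O)c(Cc2c(O)c3c(c(C(=O)[C@@H](C)CC)c2O)OC(C)(C)[C@@H](O)C3)c(O)c1C | target

**Count and risks**

Total step count: 10. Longest linear sequence: 8 (steps 1 to 7, then step 10); the pyrone branch is steps 8 and 9.

Steps most likely to fail:

1. Step 5. The beta-boryl cation may lose boron before the oxygen closes (net alkenyl transfer to an ortho-prenyl phenol), the acid may protodeboronate 8 and be trapped on boron, the quinone methide may oligomerise, or the catalyst may discriminate the alkene faces poorly. The C3 epimers are diastereomers because of the side-chain centre, so the outcome should be readable directly on 12. The fallback uses known chemistry and sets out from 5. Condensation with 3-methylbut-2-enal mediated by PhB(OH)2 (AcOH cat., toluene, reflux, water removal; ortho-alkenylation then oxa-6π electrocyclisation) should give the chromene (S)-1-[5,7-bis(benzyloxy)-2,2-dimethyl-2H-chromen-8-yl]-2-methylbutan-1-one F1. Jacobsen epoxidation with (S,S)-N,N'-bis(3,5-di-tert-butylsalicylidene)-1,2-cyclohexanediaminomanganese chloride (a trivalent manganese salen complex), NaOCl and 4-phenylpyridine N-oxide in CH2Cl2 at 0 °C is expected, by analogy with other 2,2-dimethylchromenes, to give the epoxide (S)-1-[(3S,4S)-5,7-bis(benzyloxy)-3,4-epoxy-2,2-dimethyl-3,4-dihydro-2H-chromen-8-yl]-2-methylbutan-1-one F2. Hydrogenolysis (H2, Pd/C, EtOAc) then cleaves the benzylic C4–O bond and both benzyl ethers without touching the C3–O bond, and the fallback comes back to the route at 13.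

2. Step 10. The bridging may turn statistical: enedione 20 can be captured by unreacted pyrone (pyrone homodimer), the iminium can migrate to 13 by retro-Mannich exchange, and a second alkylation or O-alkylation can compete. The fallback sets out from 13 and exchanges the roles of the partners. Eschenmoser's salt (MeCN, rt, then NaHCO3) aminomethylates the only free ring carbon to give the isolable Mannich base (S)-1-[(3S)-6-[(dimethylamino)methyl]-3,5,7-trihydroxy-2,2-dimethyl-3,4-dihydro-2H-chromen-8-yl]-2-methylbutan-1-one F3. Heating F3 with pyrone 18 in dioxane at 100 °C (thermal loss of dimethylamine, then conjugate addition of pyrone C3, the known alkylation of 1,3-dicarbonyl compounds by phenolic Mannich bases) comes back to the route at 21. The pyrone never meets a free one-carbon electrophile, so it cannot dimerise.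

3. Step 3. The magnesium may stay locked in the ketone chelate so that formylation is slow, the intermediate benzylic alkoxide may alkylate a second arene, and a long reflux with MgCl2/Et3N may enolise the ketone and erode the alpha-centre. The fallback sets out from 5 and installs the CH2OH group directly by boron-templated ortho-hydroxymethylation. PhB(OH)2, (CH2O)n and EtCO2H (cat.) in refluxing toluene with water removal should give (S)-1-[5,7-bis(benzyloxy)-2-phenyl-4H-1,3,2-benzodioxaborinin-8-yl]-2-methylbutan-1-one F4. Diol exchange with pinacol (THF, rt) releases the salicyl alcohol, and the fallback comes back to the route at 7, bypassing 6 and step 4.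

**Further compounds**

F1 | step 5 | (S)-1-[5,7-bis(benzyloxy)-2,2-dimethyl-2H-chromen-8-yl]-2-methylbutan-1-one | CC[C@H](C)C(=O)c1c(OCc2ccccc2)cc(OCc2ccccc2)c2C=CC(C)(C)Oc12
F2 | step 5 | (S)-1-[(3S,4S)-5,7-bis(benzyloxy)-3,4-epoxy-2,2-dimethyl-3,4-dihydro-2H-chromen-8-yl]-2-methylbutan-1-one | CC[C@H](C)C(=O)c1c(OCc2ccccc2)cc(OCc2ccccc2)c2c1OC(C)(C)[C@H]1O[C@H]12
F3 | step 10 | (S)-1-[(3S)-6-[(dimethylamino)methyl]-3,5,7-trihydroxy-2,2-dimethyl-3,4-dihydro-2H-chromen-8-yl]-2-methylbutan-1-one | CC[C@H](C)C(=O)c1c(O)c(CN(C)C)c(O)c2c1OC(C)(C)[C@@H](O)C2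
F4 | step 3 | (S)-1-[5,7-bis(benzyloxy)-2-phenyl-4H-1,3,2-benzodioxaborinin-8-yl]-2-methylbutan-1-one | CC[C@H](C)C(=O)c1c(OCc2ccccc2)cc(OCc2ccccc2)c2COB(c3ccccc3)Oc12
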